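The numbers in the tables come from a simulation for an exercise, noise included.

The product is what you want, so here is the quick number. Your hunch that its excess sags as the left-handed substrate runs down gets tested on one clock.

in all of them: left-handed substrate 0.099 M; right-handed substrate 0.099 M; partner 0.218 M; free catalyst 1.4 mM; racemization catalyst 99 µM

| charge | remark | time |
|---|---|---|
| Friday's | the very flask that is asked about, followed so far |  |
| flask |  | 5.0 min |

- Friday's (time / s: left-handed product / %, right-handed product / %): 10.0: 2.0, 1.4; 15.0: 3.3, 0; 25.0: 4.2, 2.1; 40.0: 6.7, 3.3; 80.0: 13.8, 7.2; 120: 19.8, 7.6

(each reading ± 1 percentage point)

- left-handed product and right-handed product together, in percent of the left-handed substrate and right-handed substrate charged together, at 5.0 min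
- excess of left-handed product over right-handed product in the product at 5.0 min
- whether the exchange between left-handed substrate and right-handed substrate keeps pace with the reaction: how far the product's excess at 5.0 min gets from its value without exchange to its value with instant exchange (above 80% keeps pace, below 20% hardly takes part, else lags behind)

- free catalyst is single-handed; left-handed substrate and right-handed substrate are mirror images of each other, charged as a racemate, each of them at the stated concentration
- an excess is below zero if the other one leads

Friday's run is this flask. Take its left-handed product at 120 s, 19.8% of the pool of both substrates charged, set it against the left-handed substrate's half of the charge, and turn that mean rate into a pseudo-first-order half-life: the reaction clock, the half-life of the left-handed substrate by reaction, read from one scattered reading as 3.50 min. Use it as a rule: the exchange keeps pace where its own half-life lies far below the clock.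

Count clocks. Friday's last reading stands at 0.571 of one, while the asked time is 1.43. I read no rate of exchange from these scattered readings, so your hunch stays open. I bet against it, as a guess: the excess pooled over Friday's readings, read as 39.5%, holds, and the exchange keeps pace. For the yield, let partner (0.218 M) and pool (0.198 M) fall together, so that reacted over unreacted grows in step with time. From the last reading that gives 48.5%.

The forecast gives 56%, 30% and "lags behind", calling the excess “too noisy to reveal the exchange rate”. The flask gives 50.5%, 48.5% and "keeps pace", 94% of the way.

    partner + free catalyst + right-handed substrate → free catalyst + right-handed product (k = 85.0 M⁻² s⁻¹)
    partner → decomposition product (k = 3.70 × 10⁻⁶ s⁻¹)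
    2 free catalyst ⇌ resting dimer, settled at all times (K = 78000 M⁻¹)
    free catalyst ⇌ dormant form (K = 0.760, k = 0.0610 s⁻¹)
    partner + free catalyst + left-handed substrate → free catalyst + left-handed product (k = 250 M⁻² s⁻¹)
    left-handed substrate + racemization catalyst ⇌ right-handed substrate + racemization catalyst, rate k6*[racemization catalyst]*[left-handed substrate] forward; the back reaction follows from the equilibrium constant (k = 580 M⁻¹ s⁻¹)

At 5.00 min the flask's exchange, by its own step and both ways together, has a relaxation half-life of 0.101 min, far shorter than the clock of 3.50 min and than the left-handed substrate's half-life by reaction then, 4.4 min. Now take the neighbour flask with 0.87 M of partner and the same racemization catalyst: scaled by the charge, its clock falls to 0.877 min, still longer than the first flask's 0.101 min, with 5.70 clocks in the time, so expect the excess to stay close. That neighbour gives 95.9% at an excess of 45.8%, a little lower than the first flask's 48.5%.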